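**Strategy.** Ring numbering: C1 (enolised carbonyl), C2 (acyl-bearing), C3 (ketone), C4 (carbinol), C5, C6 (methylenes). The ring is traced back to an open 5-oxohexanoate and this to a cyclobutane. The key step is a catalytic enantioselective [2+2] cycloaddition of the bis-silyl enediol ether of hydroxyacetone (C3, C4 and their oxygens) with trifluoroethyl acrylate (C5, C6, C1); it closes a four-membered ring by forming the C4–C5 bond next to a temporary C3–C6 bond and sets the C4 stereocentre. It exploits the 1,5-relationship of the C1 and C3 carbonyls across C6–C5–C4. Strain-driven retro-aldol opening, Dieckmann closure (C1–C2), C2-acylation and desilylation finish the route.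

Key step: step 2

Assumption: the (S)-configured oxazaborolidine–AlBr3 catalyst is taken to give the (3R) cyclobutane 4; if the sense of induction is the opposite one, its (R)-enantiomer is used and nothing else changes.
Remark: triketones 13 and 14 are written as the enol tautomer of the target SMILES, dione 6 in its diketo form; the tautomers interconvert.

Step 1
Reactants: 1 1-[(tert-butyldimethylsilyl)oxy]propan-2-one
Product: 2 (Z)-1,2-bis[(tert-butyldimethylsilyl)oxy]prop-1-ene
Conditions: TBSOTf (1.2 equiv), Et3N (1.5 equiv), CH2Cl2, 0 °C to rt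
Reagents that add atoms: tert-butyldimethylsilyl trifluoromethanesulfonate, CC(C)(C)[Si](C)(C)OS(=O)(=O)C(F)(F)F
Why: Soft enolisation with a silyl triflate and a tertiary amine (silyl enol ether formation) should place the double bond on the oxygen-bearing side and give the more substituted, heteroatom-stabilised (Z)-enediol ether; any terminal regioisomer is removed by distillation.

Step 2
Reactants: 2 (Z)-1,2-bis[(tert-butyldimethylsilyl)oxy]prop-1-ene; 3 2,2,2-trifluoroethyl acrylate
Product: 4 2,2,2-trifluoroethyl (1R,2S,3R)-2,3-bis[(tert-butyldimethylsilyl)oxy]-2-methylcyclobutane-1-carboxylate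
Conditions: (S)-B-(o-tolyl)oxazaborolidine from (S)-α,α-diphenylprolinol (10 mol%), AlBr3 (10 mol%), CH2Cl2, −78 °C
Reagents that add atoms: none
Why: The AlBr3-activated oxazaborolidine binds the acrylate carbonyl, the enediol ether attacks the β-carbon through its CH(OTBS) terminus (the charge then rests on the tertiary, oxygen-stabilised carbon), and the bound ester enolate collapses onto the silyloxocarbenium ion, so that the C4–C5 bond (cyclobutane C3–C4) and the temporary C3–C6 bond (cyclobutane C2–C1) form in one stepwise [2+2] cycloaddition. The closest known reaction type is the Lewis- or Brønsted-acid-catalysed [2+2] cycloaddition of silyl enol ethers with acrylates, which is enantioselective with this catalyst class and trifluoroethyl acrylate. The four-membered ring is closed by a Michael-type addition followed by a 4-exo-trig aldol-type attack of the enolate carbon on the oxocarbenium carbon. The catalyst shields one face of the s-trans acrylate and the enol ether approaches in the exo orientation, which should fix the (3R) carbinol centre; the centres at C1 and C2 are expected as shown and are erased in step 3. The step needs ring closure to outrun silyl transfer to the enolate (open Mukaiyama–Michael product) and a high exo preference, because an adduct with the catalyst-set C1 but the other relative configuration at C3 would carry the enantiomeric carbinol forward; the bulky TBS group on the enol oxygen and the low temperature should secure the first, the (Z)-geometry and the anti preference of siloxy and ester groups the second.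

Step 3
Reactants: 4 2,2,2-trifluoroethyl (1R,2S,3R)-2,3-bis[(tert-butyldimethylsilyl)oxy]-2-methylcyclobutane-1-carboxylate
Product: 5 2,2,2-trifluoroethyl (4R)-4-[(tert-butyldimethylsilyl)oxy]-5-oxohexanoate
Conditions: Tf2NH (5 mol%), MeOH (3 equiv), CH2Cl2, −20 to 0 °C
Reagents that add atoms: none
Why: Acid-triggered retro-aldol (push–pull) fragmentation of the donor–acceptor cyclobutane cleaves the C1–C2 bond with relief of ring strain and passes the tertiary silyl group to methanol, while the secondary silyl ether and the carbinol stereocentre, which is not involved, should be retained.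

Step 4
Reactants: 5 2,2,2-trifluoroethyl (4R)-4-[(tert-butyldimethylsilyl)oxy]-5-oxohexanoate
Product: 6 (4R)-4-[(tert-butyldimethylsilyl)oxy]cyclohexane-1,3-dione
Conditions: LiHMDS (2.2 equiv), THF, −78 to 0 °C; then cold 1 M HCl
Reagents that add atoms: none
Why: Dieckmann-type intramolecular Claisen condensation: kinetic deprotonation at the methyl group (the silyloxy-bearing methine is hindered) and 6-exo-trig attack on the activated trifluoroethyl ester, the second equivalent of base taking up the acidic dione so that the stereocentre is not enolised.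

Step 5
Reactants: 7 (E)-undec-2-enal
Product: 8 (1E,3E)-1-iodododeca-1,3-diene
Conditions: CrCl2 (6 equiv), CHI3 (2 equiv), THF, 0 °C
Reagents that add atoms: iodoform, IC(I)I
Why: Takai olefination of the enal with the geminal dichromium species from iodoform should give the iododiene with the new double bond E.

Step 6
Reactants: 9 hex-5-enoic acid; 8 (1E,3E)-1-iodododeca-1,3-diene
Product: 11 (7E,9E)-octadeca-7,9-dienoic acid, via borane adduct 10 (not isolated)
Conditions: 9-BBN (2.1 equiv), THF, 0 °C to rt; then 8, Pd(dppf)Cl2 (5 mol%), AsPh3 (5 mol%), 3 M aq. NaOH, THF/DMF, rt; then aq. HCl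
Reagents that add atoms: none
Why: Anti-Markovnikov hydroboration of the terminal alkene (the acid is first taken up as the acyloxyborane) followed by B-alkyl Suzuki–Miyaura coupling, which proceeds with retention of the diene geometry.

Step 7
Reactants: 6 (4R)-4-[(tert-butyldimethylsilyl)oxy]cyclohexane-1,3-dione; 11 (7E,9E)-octadeca-7,9-dienoic acid
Product: 13 (6R)-6-[(tert-butyldimethylsilyl)oxy]-3-hydroxy-2-[(7E,9E)-octadeca-7,9-dienoyl]cyclohex-2-en-1-one, via enol ester 12 (not isolated)
Conditions: DCC (1.1 equiv), DMAP (1.2 equiv), CH2Cl2, 0 °C to rt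
Reagents that add atoms: none
Why: Steglich-type O-acylation of the enolised dione followed by the DMAP-mediated 1,3-O-to-C acyl shift that is standard for 2-acylcyclohexane-1,3-diones; both possible enol esters converge on the C2-acyl product, driven by the stability of the chelated triketone enol.

Step 8
Reactants: 13 (6R)-6-[(tert-butyldimethylsilyl)oxy]-3-hydroxy-2-[(7E,9E)-octadeca-7,9-dienoyl]cyclohex-2-en-1-one
Product: 14 (6R)-3,6-dihydroxy-2-[(7E,9E)-octadeca-7,9-dienoyl]cyclohex-2-en-1-one
Conditions: HF (48% aq.), MeCN, 0 °C
Reagents that add atoms: none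
Why: Acidic fluoride cleavage of the secondary silyl ether under non-basic conditions should leave the triketone, the diene and the adjacent stereocentre untouched.

**Compound list**
1 | 1-[(tert-butyldimethylsilyl)oxy]propan-2-one | CC(=O)CO[Si](C)(C)C(C)(C)C | starting material
2 | (Z)-1,2-bis[(tert-butyldimethylsilyl)oxy]prop-1-ene | C/C(O[Si](C)(C)C(C)(C)C)=C/O[Si](C)(C)C(C)(C)C | intermediate
3 | 2,2,2-trifluoroethyl acrylate | C=CC(=O)OCC(F)(F)F | starting material
4 | 2,2,2-trifluoroethyl (1R,2S,3R)-2,3-bis[(tert-butyldimethylsilyl)oxy]-2-methylcyclobutane-1-carboxylate | O=C(OCC(F)(F)F)[C@@H]1C[C@@H](O[Si](C)(C)C(C)(C)C)[C@@]1(C)O[Si](C)(C)C(C)(C)C | intermediate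
5 | 2,2,2-trifluoroethyl (4R)-4-[(tert-butyldimethylsilyl)oxy]-5-oxohexanoate | CC(=O)[C@H](O[Si](C)(C)C(C)(C)C)CCC(=O)OCC(F)(F)F | intermediate
6 | (4R)-4-[(tert-butyldimethylsilyl)oxy]cyclohexane-1,3-dione | O=C1CC[C@@H](O[Si](C)(C)C(C)(C)C)C(=O)C1 | intermediate
7 | (E)-undec-2-enal | CCCCCCCC/C=C/C=O | starting material
8 | (1E,3E)-1-iodododeca-1,3-diene | CCCCCCCC/C=C/C=C/I | intermediate
9 | hex-5-enoic acid | C=CCCCC(=O)O | starting material
10 | 9-borabicyclo[3.3.1]nonan-9-yl 6-(9-borabicyclo[3.3.1]nonan-9-yl)hexanoate (not isolated) | O=C(CCCCCB1C2CCCC1CCC2)OB1C2CCCC1CCC2 | intermediate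
11 | (7E,9E)-octadeca-7,9-dienoic acid | CCCCCCCC/C=C/C=C/CCCCCC(=O)O | intermediate
12 | (4R)-4-[(tert-butyldimethylsilyl)oxy]-3-oxocyclohex-1-en-1-yl (7E,9E)-octadeca-7,9-dienoate (not isolated) | CCCCCCCC/C=C/C=C/CCCCCC(=O)OC1=CC(=O)[C@H](O[Si](C)(C)C(C)(C)C)CC1 | intermediate
13 | (6R)-6-[(tert-butyldimethylsilyl)oxy]-3-hydroxy-2-[(7E,9E)-octadeca-7,9-dienoyl]cyclohex-2-en-1-one | CCCCCCCC/C=C/C=C/CCCCCC(=O)C1=C(O)CC[C@@H](O[Si](C)(C)C(C)(C)C)C1=O | intermediate
14 | (6R)-3,6-dihydroxy-2-[(7E,9E)-octadeca-7,9-dienoyl]cyclohex-2-en-1-one | CCCCCCCC/C=C/C=C/CCCCCC(=O)C1=C(O)CC[C@@H](O)C1=O | target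

**Total step count:** 8. **Longest linear sequence:** 6 steps (steps 1, 2, 3, 4, 7, 8).

**Steps most likely to fail**

Step 2. Silyl transfer from the oxocarbenium ion to the ester enolate may outrun ring closure and give the open-chain adduct. The facial or exo preference may also be low, which would erode the enantiomeric purity of the carbinol centre once C1 is erased. The fallback replaces catalyst control by a covalent auxiliary; it sets out from 2 and comes back at 6. Commercial (−)-8-phenylmenthol is esterified with acryloyl chloride to (−)-8-phenylmenthyl acrylate F1. F1 and 2 are combined under EtAlCl2 in CH2Cl2 at −78 °C in a diastereoselective [2+2] cycloaddition, which should give the 8-phenylmenthyl cyclobutanecarboxylate F2 (the antipodal auxiliary is used if the shielded face proves to be the other one). Opening as in step 3 gives the 8-phenylmenthyl keto ester F3, and LiHMDS closes it to 6 with release of the auxiliary.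

Step 4. Proton transfer between the methyl-ketone enolate, the ester α-methylene and the C4 methine before ring closure may epimerise C4, and the ester enolate may re-close to cyclobutanols. The fallback replaces the Claisen closure by an aldol closure and an oxidation; it sets out from 4 and comes back at 6. The ester of 4 is reduced with DIBAL-H (CH2Cl2, −78 °C) to the cyclobutanecarbaldehyde F4 while the ketone is still masked in the ring. Opening with catalytic Tf2NH in wet CH2Cl2 gives the keto aldehyde F5, an L-proline-catalysed 6-enolexo aldol of the methyl ketone onto the aldehyde gives the hydroxy ketone F6, and Dess–Martin periodinane oxidises it to 6.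

Step 7. The O-to-C acyl shift may stall at the enol ester next to the bulky silyloxy group, and nucleophilic catalysis may lead to silyl loss or migration. The fallback installs the acyl group before the six-membered ring is closed; it sets out from 5 and 11 and comes back at 13. Acid 11 is converted with oxalyl chloride and catalytic DMF into the acid chloride F7. Soft enolisation of 5 (MgBr2·OEt2, i-Pr2NEt, CH2Cl2) and C-acylation with F7 give the diketo ester F8. Its magnesium-chelated diketonate should close through the central carbon onto the trifluoroethyl ester (Claisen cyclisation, on warming or with DBU) to give 13. Should ring closure precede acylation, the magnesium enolate of 6 is C-acylated by F7 and the same compound 13 results.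

**Further compounds**
F1 | step 2 | (1R,2S,5R)-5-methyl-2-(2-phenylpropan-2-yl)cyclohexyl acrylate | C=CC(=O)O[C@@H]1C[C@H](C)CC[C@H]1C(C)(C)c1ccccc1
F2 | step 2 | (1R,2S,5R)-5-methyl-2-(2-phenylpropan-2-yl)cyclohexyl (1R,2S,3R)-2,3-bis[(tert-butyldimethylsilyl)oxy]-2-methylcyclobutane-1-carboxylate | O=C(O[C@@H]1C[C@H](C)CC[C@H]1C(C)(C)c1ccccc1)[C@@H]1C[C@@H](O[Si](C)(C)C(C)(C)C)[C@@]1(C)O[Si](C)(C)C(C)(C)C
F3 | step 2 | (1R,2S,5R)-5-methyl-2-(2-phenylpropan-2-yl)cyclohexyl (4R)-4-[(tert-butyldimethylsilyl)oxy]-5-oxohexanoate | CC(=O)[C@H](O[Si](C)(C)C(C)(C)C)CCC(=O)O[C@@H]1C[C@H](C)CC[C@H]1C(C)(C)c1ccccc1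
F4 | step 4 | (1R,2S,3R)-2,3-bis[(tert-butyldimethylsilyl)oxy]-2-methylcyclobutane-1-carbaldehyde | O=C[C@@H]1C[C@@H](O[Si](C)(C)C(C)(C)C)[C@@]1(C)O[Si](C)(C)C(C)(C)C
F5 | step 4 | (4R)-4-[(tert-butyldimethylsilyl)oxy]-5-oxohexanal | CC(=O)[C@H](O[Si](C)(C)C(C)(C)C)CCC=O
F6 | step 4 | (2R)-2-[(tert-butyldimethylsilyl)oxy]-5-hydroxycyclohexan-1-one (both configurations at C5) | O=C1CC(O)CC[C@H]1O[Si](C)(C)C(C)(C)C
F7 | step 7 | (7E,9E)-octadeca-7,9-dienoyl chloride | CCCCCCCC/C=C/C=C/CCCCCC(=O)Cl
F8 | step 7 | 2,2,2-trifluoroethyl (4R,13E,15E)-4-[(tert-butyldimethylsilyl)oxy]-5,7-dioxotetracosa-13,15-dienoate | CCCCCCCC/C=C/C=C/CCCCCC(=O)CC(=O)[C@H](O[Si](C)(C)C(C)(C)C)CCC(=O)OCC(F)(F)F
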